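## Retrosynthetic overview
1. Target 23 comes from oxidation of the C15 alcohol 22. Ring D is closed last by a 5-exo vinyl-radical C16–C13 cyclisation of enyne 21, so C13 is dictated by C8.
2. Key step: one intermolecular Diels–Alder of butadiene with the transient 3-formyl-5-spiro-5,6-dihydropyran-2-one 17 builds ring C, quaternary C8 and C9. This avoids a tethered IMDA and a B-ring oxidative cleavage. The spiro ring A blocks one face.
3. Spiro C10 and the δ-lactone come from an Fe–H (MHAT) Giese addition of ring-A alkene 10 to methyl acrylate, followed by lactonisation.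
4. The concave-face OMe at C6 is set by hydride capture of an O-methyl-lactonium ion, so hydride rather than MeOH is the incoming group.
5. Ring A (C4, C5) comes from a catalytic enantioselective Diels–Alder of methacrolein with diene 6. Ring order: A → γ-lactone/THF → spiro δ-lactone → C → D.

**Assumptions**
- Atom labels C1–C20 follow ent-kaurane numbering of the target, which is (4R,5R,6R,8S,9S,10R,13R).
- The sense of induction in step 5 is assigned from the formyl C–H···O model. If the antipode forms, the (S)-catalyst is used, and both are commercial.
- The C15 carbinol epimers in 21 and 22 are not specified, because both converge on 23.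

## Route

**Step 1**
Reactants: 1, 2-butyne-1,4-diol
Product: 2, (E)-2-(tributylstannyl)but-2-ene-1,4-diol (the two CH2OH groups are cis)
Conditions: n-Bu3SnH, PdCl2(PPh3)2 (2 mol %), THF, 0 °C → rt
Reagents that add atoms: tributyltin hydride, CCCC[SnH](CCCC)CCCC
Why: Pd-catalysed hydrostannation is a strict syn addition on a symmetrical alkyne, so there is no regiochemical issue and the two CH2O arms end up cis, as needed for an "outside" diene substituent.

**Step 2**
Reactants: 2
Product: 3, (E)-4-(tert-butyldimethylsilyloxy)-2-(tributylstannyl)but-2-en-1-ol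
Conditions: TBSCl (1.0 equiv), imidazole, CH2Cl2, −20 → 0 °C
Reagents that add atoms: TBSCl, CC(C)(C)[Si](C)(C)Cl
Why: This is a sterically controlled monosilylation, because the CH2OH geminal to the bulky Bu3Sn group is shielded and only the remote (future C6) hydroxyl reacts.

**Step 3**
Reactants: 3; 4, vinyl bromide
Product: 5, (Z)-4-(tert-butyldimethylsilyloxy)-2-vinylbut-2-en-1-ol (vinyl trans to CH2OTBS)
Conditions: Pd(PPh3)4 (5 mol %), CuCl, LiCl, DMSO, 60 °C
Reagents that add atoms: vinyl bromide (4), C=CBr
Why: A Cu(I)-accelerated Stille coupling suits hindered 1-substituted vinylstannanes and retains alkene geometry, and the free allylic alcohol is used because an allylic acetate would be ionised by Pd(0).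

**Step 4**
Reactants: 5
Product: 6, (Z)-4-(tert-butyldimethylsilyloxy)-2-vinylbut-2-en-1-yl acetate
Conditions: Ac2O, Et3N, DMAP (cat.), CH2Cl2, 0 °C
Reagents that add atoms: acetic anhydride, CC(=O)OC(C)=O
Why: Simple acylation gives an acyclic ester on O-20 that survives steps 5–9 and weakens the competing "para"-directing effect of the C10 substituent in step 5.

**Step 5**
Reactants: 6; 7, methacrolein
Product: 8, (1R,2S)-3-(acetoxymethyl)-2-(TBSO-methyl)-1-methylcyclohex-3-ene-1-carbaldehyde (CHO = C19 on C4, CH2OTBS = C6 on C5, cis; alkene C1=C10)
Conditions: (R)-o-tolyl-oxazaborolidine·Tf2NH (15 mol %), CH2Cl2, −78 → −40 °C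
Reagents that add atoms: methacrolein (7), C=C(C)C=O
Why: In this catalytic enantioselective Diels–Alder (cationic oxazaborolidine), the unsubstituted diene terminus bonds first to the enal CH2 ("ortho" adduct), the catalyst-shielded enal face fixes quaternary C4, and the CHO-endo transition state with the E-terminus places C6 cis to C19 and so sets C5.

**Step 6**
Reactants: 8
Product: 9, [(5R,6R)-5,6-bis(hydroxymethyl)-5-methylcyclohex-1-en-1-yl]methyl acetate
Conditions: NaBH4, MeOH, 0 °C; AcOH quench, then NH4F, 50 °C (one pot)
Reagents that add atoms: none
Why: Chemoselective aldehyde reduction followed by near-neutral fluoride desilylation leaves the allylic acetate and both stereocentres untouched.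

**Step 7**
Reactants: 9
Product: 10, (3aR,7aR)-7-(acetoxymethyl)-3a-methyl-3a,4,5,7a-tetrahydroisobenzofuran-1(3H)-one (cis-fused γ-lactone, C6=O, O–C19H2)
Conditions: TEMPO (10 mol %), PhI(OAc)2 (2.5 equiv), CH2Cl2, rt (no base)
Reagents that add atoms: none
Why: TEMPO oxidative lactonisation of the 1,4-diol oxidises the unhindered C6 carbinol rather than neopentyl C19, and the resulting lactol is oxidised on to the lactone with the correct C6/C19 oxidation pattern.

**Step 8**
Reactants: 10; 11, methyl acrylate
Product: 12, the saturated cis-lactone carrying at C10 an α-CH2OAc (C20) and a β-CH2CH2CO2Me (C9–C8–C7) group, (4R,5R,10R)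
Conditions: Fe(acac)3, PhSiH3, methyl acrylate (3 equiv), EtOH/ethylene glycol, 60 °C
Reagents that add atoms: methyl acrylate (11), C=CC(=O)OC
Why: In this MHAT Giese reaction (reductive olefin coupling), Fe–H delivers H• to C1 and the tertiary C10 radical adds to acrylate from the face opposite the C5–C6 bond and the axial C19, so C9 ends trans to C6 and quaternary C10 is set.

**Step 9**
Reactants: 12
Product: 13, the (6R)-methyl acetal of 12 (6,19-epoxy-6-OMe; H-6 cis to H-5, OMe cis to C10)
Conditions: Me3OBF4, 2,6-di-tert-butyl-4-methylpyridine, CH2Cl2, rt; then n-Bu4NBH4, −78 °C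
Reagents that add atoms: trimethyloxonium tetrafluoroborate, C[O+](C)C.F[B-](F)(F)F
Why: Proposed new method: the lactone (an E-ester) is O-methylated much faster than the two acyclic Z-esters to give a planar 2-methoxyoxolanylium ion, and borohydride then adds irreversibly from the convex face (the H-5/CH3-18 side, since the concave face is roofed by axial C20H2OAc), which forces OMe onto the concave face, the opposite of MeOH addition to an oxocarbenium ion; the closest known reactions are Meerwein lactonium salt formation and Borch-type hydride reduction of O-alkylated amides.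

**Step 10**
Reactants: 13
Product: 14, the spiro δ-lactone (C10–C20H2–O–C7(=O)–C8H2–C9H2) fused to the ring-A methyl acetal
Conditions: K2CO3, MeOH, rt; then toluene, 80 °C
Reagents that add atoms: none
Why: Deacetylation followed by transesterification gives the gem-disubstituted δ-lactone, and the basic medium cannot epimerise the kinetic acetal.

**Step 11**
Reactants: 14; 15, 2,2,2-trifluoroethyl formate
Product: 16, the 8-formyl (hydroxymethylene) lactone
Conditions: LDA, THF, −78 °C; then 15
Reagents that add atoms: 2,2,2-trifluoroethyl formate (15), O=COCC(F)(F)F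
Why: This Claisen-type C-formylation acts on the only enolisable position (C8) and introduces C15.

**Step 12**
Reactants: 16
Product: 17, the 3-formyl-5-spiro-5,6-dihydro-2H-pyran-2-one (C8=C9), used crude
Conditions: PhSeCl, pyridine, CH2Cl2, 0 °C; then 30 % H2O2, 0 °C
Reagents that add atoms: none
Why: α-Selenenylation of the β-dicarbonyl enol followed by selenoxide syn-elimination can only occur towards C9–H and gives the doubly activated alkene under pyridine-buffered conditions.

**Step 13 (key step)**
Reactants: 17; 18, 1,3-butadiene
Product: 19, the cis-fused cyclohexene–lactone aldehyde, (8S,9S), with C12=C13, CHO (C15) on C8 cis to H-9, and C11/C14 on the lactone face bearing C1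
Conditions: butadiene (excess), BHT, toluene, sealed tube, 25 → 70 °C
Reagents that add atoms: 1,3-butadiene (18), C=CC=C
Why: This is an intermolecular Diels–Alder of a 2-formyl-enone-type dienophile, in which suprafacial addition to the ring Z-alkene makes C7/C10 cis, the diene enters from the C1H2 side because the other face carries C5, the acetal and C4, and any hetero-Diels–Alder adduct converges on 19 by Claisen rearrangement on warming.

**Step 14**
Reactants: 19; 20, ethynylmagnesium bromide
Product: 21, the C15 propargylic alcohol (epimers)
Conditions: HC≡CMgBr, THF, −78 → −20 °C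
Reagents that add atoms: ethynylmagnesium bromide (20), C#C[Mg]Br
Why: Grignard 1,2-addition is chemoselective for the aldehyde over the lactone and supplies C16/C17, and the new carbinol centre is erased in step 16.

**Step 15**
Reactants: 21
Product: 22, 15-hydroxy-16-methylene bicyclo[3.2.1]octane (the 15-dihydro target), 13R
Conditions: n-Bu3SnH (syringe pump), AIBN, benzene, 80 °C; then SiO2, CH2Cl2, rt
Reagents that add atoms: none (tin is removed and only H is retained)
Why: In this stannyl-radical enyne cyclisation, Bu3Sn• adds to the alkyne terminus, the C16 vinyl radical closes 5-exo onto C13 on the only face the C8 tether can reach (which sets C13), and neutral silica protodestannylation reveals the exocyclic methylene.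

**Step 16**
Reactants: 22
Product: 23, Ludongnin J
Conditions: Dess–Martin periodinane, NaHCO3, CH2Cl2, 0 °C → rt
Reagents that add atoms: none
Why: Buffered Dess–Martin oxidation of the allylic alcohol gives the α-methylene ketone without acid, so the C6 acetal and the non-enolisable C8 are untouched.

## Compound list
1 | 2-butyne-1,4-diol | OCC#CCO | starting material
2 | (E)-2-(tributylstannyl)but-2-ene-1,4-diol | OC/C=C(/[Sn](CCCC)(CCCC)CCCC)CO | intermediate
3 | (E)-4-TBSO-2-(tributylstannyl)but-2-en-1-ol | CC(C)(C)[Si](C)(C)OC/C=C(/[Sn](CCCC)(CCCC)CCCC)CO | intermediate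
4 | vinyl bromide | C=CBr | starting material
5 | (Z)-4-TBSO-2-vinylbut-2-en-1-ol | CC(C)(C)[Si](C)(C)OC/C=C(/C=C)CO | intermediate
6 | (Z)-4-TBSO-2-vinylbut-2-enyl acetate | CC(C)(C)[Si](C)(C)OC/C=C(/C=C)COC(C)=O | intermediate
7 | methacrolein | C=C(C)C=O | starting material
8 | ring-A Diels–Alder aldehyde | O=C[C@]1(C)CCC=C(COC(C)=O)[C@@H]1CO[Si](C)(C)C(C)(C)C | intermediate
9 | ring-A 1,4-diol | OC[C@]1(C)CCC=C(COC(C)=O)[C@@H]1CO | intermediate
10 | cis-fused γ-lactone (C6=O) | O=C1OC[C@]2(C)CCC=C(COC(C)=O)[C@H]12 | intermediate
11 | methyl acrylate | C=CC(=O)OC | starting material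
12 | C10-quaternary Giese adduct | O=C1OC[C@]2(C)CCC[C@@](COC(C)=O)(CCC(=O)OC)[C@H]12 | intermediate
13 | (6R)-methyl acetal | CO[C@@H]1OC[C@]2(C)CCC[C@@](COC(C)=O)(CCC(=O)OC)[C@H]12 | intermediate
14 | spiro δ-lactone | CO[C@@H]1OC[C@]2(C)CCC[C@]3(COC(=O)CC3)[C@H]12 | intermediate
15 | 2,2,2-trifluoroethyl formate | O=COCC(F)(F)F | starting material
16 | 8-(hydroxymethylene) lactone | CO[C@@H]1OC[C@]2(C)CCC[C@]3(COC(=O)C(=CO)C3)[C@H]12 | intermediate
17 | 3-formyl spiro-dihydropyranone | CO[C@@H]1OC[C@]2(C)CCC[C@]3(COC(=O)C(C=O)=C3)[C@H]12 | intermediate
18 | 1,3-butadiene | C=CC=C | starting material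
19 | ring-C Diels–Alder aldehyde | O=C[C@]12CC=CC[C@H]1[C@@]1(CCC[C@@]3(C)CO[C@@H](OC)[C@H]31)COC2=O | intermediate
20 | ethynylmagnesium bromide | C#C[Mg]Br | starting material
21 | C15 propargylic alcohol (C15 epimers) | C#CC(O)[C@]12CC=CC[C@H]1[C@@]1(CCC[C@@]3(C)CO[C@@H](OC)[C@H]31)COC2=O | intermediate
22 | 15-hydroxy-16-ene (C15 epimers) | C=C1C(O)[C@]23C[C@H]1CC[C@H]2[C@@]1(CCC[C@@]2(C)CO[C@@H](OC)[C@H]21)COC3=O | intermediate
23 | Ludongnin J | C=C1C(=O)[C@]23C[C@H]1CC[C@H]2[C@@]1(CCC[C@@]2(C)CO[C@@H](OC)[C@H]21)COC3=O | target

## Totals
- Total steps: 16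
- Longest linear sequence: 16

## Three steps most likely to fail
1. **Step 13.** The β-carbon is neopentyl and next to the spiro centre, and 17 is labile.
   - Fallback: use 2-(tert-butyldimethylsilyloxy)butadiene, which is far more nucleophilic and which the para rule directs to place oxygen at C12.
   - Ring D is then closed by Au(I)-catalysed 5-exo-dig attack of the resulting C12=C13 silyl enol ether on the C15 propargylic alkyne.
   - The C12 ketone is deleted (tosylhydrazone/catecholborane) before the final oxidation.
2. **Step 9.** The risks are selective lactonium formation and hydride capture, and later survival of the kinetic acetal.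
   - Fallback: on the C20-O-TBDPS analogue of 10, reduce the lactone to the lactol with DIBAL-H.
   - Convert the lactol to the convex-face anomeric bromide.
   - Displace the bromide with MeOH on insoluble silver silicate. This SN2-type glycosidation proceeds with inversion and places OMe on the concave face.
3. **Step 5.** The 1- and 2-substituents of the diene direct regiochemistry in opposite senses, and endo selectivity and ee are also at risk.
   - Fallback: build lactone 10 from a thermal endo Diels–Alder of citraconic anhydride with (E)-penta-2,4-dienyl acetate.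
   - Reduce the hindered carbonyl selectively with NaBH4.
   - Resolve at the C20 alcohol/acetate stage with a lipase.
   - Move the alkene from C1=C2 to C1=C10 with Co(salen)/silane.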